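## Analysis of the target

Callophycoic acid H (30) is a trans-fused decalin: ring A is C1–C5 plus C10 and ring B is C5–C10 (labdane-type locants, used below also for the corresponding atoms of every intermediate; β is the face of the C10 methyl group). C3 bears bromine, C4 a methyl group and a 4-methylpent-3-enyl chain, C10 a methyl group, C8 an exocyclic methylene (C17), and C9 is joined through the benzylic carbon C11 to C5′ of a 3′-bromo-4′-hydroxybenzoic acid. The five stereocentres are 3β-Br (equatorial), 4β-CH3 (axial) with the chain 4α, 5α-H, 10β-CH3 and 9β-CH2Ar (equatorial): the ring fusion is trans, the two methyl groups are syn-diaxial, and bromine is cis to the C4 methyl group and trans to the C4 chain. Sensitive groups are the secondary bromide (elimination, and Grob fragmentation whenever an alkoxide sits on C5), the two alkenes (acid causes migration, cyclisation and addition of the neighbouring phenol to C8), the aryl bromide (zerovalent palladium when heated, reducing metals) and the free phenol and acid. The hard part is the C3–C4–C5–C10 array: the bromide is neopentylic and cannot be made by substitution, and two quaternary carbons stand 1,3 to each other across the ring fusion. The strategy rests on the C3–C4–C5 segment: bromine on C3 and the chain on C4 are anti, and C5 on the other side of C4 can be a carbonyl carbon at an earlier stage. That is the pattern left when a bromonium ion on C3=C4 is opened by a group shifting from a C5 carbinol, and the C5 ketone so formed is the handle for ring B.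

## Retrosynthetic reasoning

**30 from 29.** The two acyl–oxygen bonds of methyl ester/aryl pivalate 29 are cut last. Both fall to hydroxide in one operation, so no acid touches the alkenes or lets the phenol add to C8.

**29 from 27 and 28.** The C8=C17 bond is cut back to the C8 ketone 27 and the one-carbon unit 28. A ketone fixes the exocyclic position of the alkene, which elimination or a cationic termination would not, and it serves beforehand to control C9.

**27 from 22 by way of 24 and 25.** The trisubstituted alkene is cut at CH=C(CH3)2 into aldehyde 25 and phosphonium salt 26; 25 goes back through alcohol 24 to the terminal alkene of 22. The three carbons of the allyl group are thus the first three carbons of the side chain. The alkene is made late because a trisubstituted alkene would not survive the acid that closes ring B, whereas a monosubstituted one does.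

**22 from 16 and 20; 20 from 17.** The C9–C11 bond is cut to the enolate of bicyclic β-keto ester 16 and benzylic bromide 20, with the C9 carboxyl removed afterwards through 21. The ester makes C9, not C7, the nucleophilic carbon, and its loss leaves a C9–H centre that settles equatorial. The arene comes complete with its bromine from commercial phenol 17, so no palladium step has to tell an aryl bromide from a vinyl triflate.

**16 from 15.** Ring B is opened at C9–C10, giving monocyclic β-keto ester 15 with a tetrasubstituted C5=C10 alkene. The forward step protonates C5 and lets the enol capture the C10 cation. It must give the trans ring fusion and the right sense relative to C3/C4. An allylsilane terminator would give the methylene group directly but is protonated faster than the ring alkene, so an acid-stable enol terminator is used and the alkene is made from the ketone.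

**15 from 8 and 9 through 10, 11, 12 and 13.** The C5–C6 bond is cut to enol triflate 8 and zinc homoenolate 9; the C8–C9 bond is made by acylating 12 with acid 11 and trapping with 13. Cross-coupling at C5 avoids adding any nucleophile to the C5 carbonyl, where the alkoxide would be set up for Grob fragmentation with the C3 bromide.

**8 from 5 and 6 through 7.** The C10 methyl group and the triflate come from ketone 5. Because C4 is quaternary, enolisation can only occur towards C10, so both steps are regiochemically unambiguous.

**5 from 3 and 4 (key disconnection).** The C3–Br bond and the C4–CH2 bond of the allyl group are cut together, giving tertiary allylic alcohol 3 and the bromonium source 4. The forward step builds the neopentylic bromide by addition to an alkene and the quaternary carbon by a 1,2-shift, and sets both centres from the single carbinol centre of 3.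

**3 from 1 and 2.** The carbinol C–C bond is cut to enone 1 and allylboronate 2. One catalytic enantioselective 1,2-addition supplies all the absolute stereochemistry of the route.

## Alternatives that were turned down

**Alternative 1:** Both carbocycles would come from one intramolecular Diels–Alder reaction. The cut runs through C5–C10 and C8–C9 and leads to an open-chain triene: an (E,E)-diene over C5–C8 and a β,β-disubstituted (E)-enoate at C9=C10, linked by C1–C4. Heat or a Lewis acid would give the trans-fused octalin ester A1, with C3 still a silyl ether, C17 a protected hydroxymethyl group and C11 an ester.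
- For it: two rings and four stereocentres (C5, C8, C9, C10) arise in one step, and the ring fusion and C9 follow from the transition-state geometry. On this point it is stronger than the route chosen here, whose ring-B closure relies on a weaker conformational bias.
- Against it: the dienophile has two β-substituents and the diene terminus C5 is neopentylic, so the cycloaddition is sterically demanding. C4 and the C3 carbinol must be built in an acyclic precursor. In A1 the C3 oxygen has the orientation of the final bromine, so bromide would have to replace it at a neopentylic carbon with net retention. The C6=C7 alkene, the hydroxymethyl group and the ester all need further steps.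
- Comparison: the chosen route offers instead a C–Br bond made by addition, and a key-step precursor reached in one step.

**Alternative 2:** The arene would be attached last by an aryne relay, cutting C11–C5′ and C4′–O. A primary C11 organomagnesium reagent from the finished bromodecalin would add to a 3-bromoaryne, and the arylmagnesium formed next to bromine would be borylated and oxidised to the phenol, giving tert-butyl ester A2.
- For it: two bonds form in one flask, the union is highly convergent, and the phenol appears unprotected with the regiochemistry dictated by aryne polarisation. In convergence it is stronger than the route here, which needs three fragment steps and a protecting group.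
- Against it: the whole stereochemical problem of the bromodecalin lies outside this disconnection. A primary Grignard reagent would have to be made beside a secondary bromide and a homoallylic alkene. The ortho-bromo arylmagnesium intermediate is itself an aryne precursor. The oxidation must spare two alkenes.
- Comparison: the chosen strategy spends its key step on the decalin and joins the arene through a stable benzylic bromide.

**Alternative 3:** The arene would be built on the terpenoid, cutting C5′–C6′ and C3′–C4′. The bis-silyl ketene acetal of a decalin-propanoic acid would add to methyl 3-bromocoumalate A4, and loss of CO2 and silanol would give methyl ester A3.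
- For it: the substitution pattern of the arene is fixed by the cycloaddition, the phenol is free, and no benzylic halide or protecting group is needed. In protecting-group economy it is stronger than the route here.
- Against it: it again needs the complete bromodecalin, now with a two-carbon longer appendage. The ketene acetal must be made with strong base beside the bromide. The thermal cycloaddition and cycloreversion run in the presence of two alkenes. The regiochemistry with bromine on the pyrone is not secured by close analogy.
- Comparison: the chosen route buys the arene and puts its effort into C3–C4–C5–C10.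

Key step: step 2

Remark 1: diisopropyl allylboronate (2) is taken as a purchased reagent; where it is not stocked it is distilled after reaction of allylmagnesium bromide with triisopropyl borate.

Remark 2: the (R)-diol catalyst is written in step 1 by analogy with aryl methyl ketones; whichever antipode gives (R)-3 in a first run is the one used.

## Route

Step 1
Reactants: 1 2-methylcyclohex-2-en-1-one; 2 diisopropyl allylboronate
Product: 3 (1R)-2-methyl-1-(prop-2-en-1-yl)cyclohex-2-en-1-ol
Conditions: (R)-3,3′-dibromo-1,1′-bi-2-naphthol (15 mol %), PhCF3/toluene 3:1, −35 °C; aq. NaHCO3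
Reagents that add atoms: diisopropyl allylboronate, C=CCB(OC(C)C)OC(C)C
Why: Diol-catalysed asymmetric allylboration of a ketone: exchange of one isopropoxy group for the binaphthol gives a more Lewis acidic allylboronate that adds through a closed six-membered transition state, so only 1,2-addition is expected; the carbinol centre (C5) is set by the catalyst.

Step 2
Reactants: 3 (1R)-2-methyl-1-(prop-2-en-1-yl)cyclohex-2-en-1-ol; 4 N-bromosuccinimide
Product: 5 (2R,3R)-3-bromo-2-methyl-2-(prop-2-en-1-yl)cyclohexan-1-one (bromine cis to methyl, trans to allyl)
Conditions: NBS (1.05 equiv), CH2Cl2/(CF3)2CHOH 9:1, −40 → 0 °C, dark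
Reagents that add atoms: N-bromosuccinimide, O=C1CCC(=O)N1Br
Why: NBS transfers Br+ to the trisubstituted ring alkene C3=C4, which is far more nucleophilic than the monosubstituted alkene of the allyl group. In the bromonium ion on the hydroxyl face the C5–allyl bond is antiperiplanar to the C4–Br bond, the allyl group being pseudoaxial to avoid allylic 1,2-strain with the C4 methyl group and shielding the other face; it shifts from C5 to C4 as the bromonium ion opens, the carbinol becomes the ketone and succinimide takes the proton. The closest known reaction type is the halonium-induced semipinacol rearrangement of tertiary allylic alcohols to β-halo ketones with an α-quaternary carbon; migration of a plain allyl group in a cyclohexenol lies at the less explored edge of that class. No ring closes. C3 is set by the anti addition of bromine and migrating carbon across C3=C4, and C4 by the allyl group arriving on the face it occupied at C5, so the carbinol centre of 3 dictates both (bromine cis to methyl). The step needs chemoselectivity between the two alkenes, secured by their substitution, and migration in preference to epoxide closure from the other bromonium ion and to ring contraction. Bromonium formation is reversible, the weakly acidic non-nucleophilic cosolvent keeps epoxide closure reversible, and the ring bond C5–C10 cannot align with the breaking C4–Br bond.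

Step 3
Reactants: 5 (2R,3R)-3-bromo-2-methyl-2-(prop-2-en-1-yl)cyclohexan-1-one; 6 iodomethane
Product: 7 (2R,3R)-3-bromo-2,6-dimethyl-2-(prop-2-en-1-yl)cyclohexan-1-one (both C6 epimers)
Conditions: LiN(iPr)2, THF, −78 °C; MeI, −78 → −30 °C
Reagents that add atoms: iodomethane, CI
Why: Kinetic enolate alkylation; C4 is quaternary, so only the C10 enolate can form and iodomethane C-alkylates it, the new C10 centre being a mixture that is erased in step 4. No nucleophile adds to the carbonyl and no hydrogen lies between carbonyl and bromide, so neither Grob fragmentation nor β-elimination has a pathway.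

Step 4
Reactants: 7 (2R,3R)-3-bromo-2,6-dimethyl-2-(prop-2-en-1-yl)cyclohexan-1-one
Product: 8 (5R,6R)-5-bromo-2,6-dimethyl-6-(prop-2-en-1-yl)cyclohex-1-en-1-yl trifluoromethanesulfonate
Conditions: KN(SiMe3)2, THF, −78 °C; PhNTf2, −78 → 0 °C
Reagents that add atoms: N-phenyl-bis(trifluoromethanesulfonimide), O=S(=O)(N(c1ccccc1)S(=O)(=O)C(F)(F)F)C(F)(F)F
Why: Enol triflate formation by O-sulfonylation of the potassium enolate; C10 is the only enolisable position, so the tetrasubstituted C5=C10 triflate is the single regioisomer and both epimers of 7 converge.

Step 5
Reactants: 8 enol triflate; 9 (3-ethoxy-3-oxopropyl)zinc bromide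
Product: 10 ethyl 3-[(5R,6R)-5-bromo-2,6-dimethyl-6-(prop-2-en-1-yl)cyclohex-1-en-1-yl]propanoate
Conditions: 9 (1.5 equiv), PdCl2(dppf) (5 mol %), THF/NMP, 50 °C
Reagents that add atoms: (3-ethoxy-3-oxopropyl)zinc bromide, CCOC(=O)CC[Zn]Br
Why: Negishi sp2–sp3 cross-coupling forming C5–C6; zerovalent palladium inserts into the vinyl C–O bond (2,6,6-trisubstituted cyclohexenyl triflates are established partners) and the chelated zinc homoenolate transmetalates without β-hydride loss. The unactivated secondary bromide and the terminal alkene are not expected to react, and no stereocentre is formed.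

Step 6
Reactants: 10 ethyl ester
Product: 11 3-[(5R,6R)-5-bromo-2,6-dimethyl-6-(prop-2-en-1-yl)cyclohex-1-en-1-yl]propanoic acid
Conditions: LiOH·H2O, THF/H2O 3:1, rt; then 1 M HCl to pH 3
Reagents that add atoms: lithium hydroxide, [Li+].[OH-]
Why: Ester saponification; the neopentylic secondary bromide resists substitution under these conditions and there is no C5 carbonyl left to fragment.

Step 7
Reactants: 11 carboxylic acid; 12 2,2-dimethyl-1,3-dioxane-4,6-dione (Meldrum's acid); 13 prop-2-en-1-ol
Product: 15 prop-2-en-1-yl 5-[(5R,6R)-5-bromo-2,6-dimethyl-6-(prop-2-en-1-yl)cyclohex-1-en-1-yl]-3-oxopentanoate, via acyl Meldrum's acid 14 (not isolated)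
Conditions: 12, DCC, DMAP, CH2Cl2, 0 °C → rt; filter, concentrate; 13 (5 equiv), toluene, 90 °C
Reagents that add atoms: Meldrum's acid, CC1(C)OC(=O)CC(=O)O1; prop-2-en-1-ol, C=CCO
Why: Oikawa–Yonemitsu β-keto ester synthesis forming C8–C9: carbodiimide-mediated C-acylation of Meldrum's acid, then thermal loss of acetone and CO2 to an acylketene that the alcohol traps. The allyl ester is chosen because it survives the Lewis acid of step 8 and can be removed without base in step 13.

Step 8
Reactants: 15 allyl β-keto ester
Product: 16 prop-2-en-1-yl 3β-bromo-4β,10β-dimethyl-8-oxo-4α-(prop-2-en-1-yl)-trans-decalin-9-carboxylate (labdane locants; 5α-H; C9 epimers and enol)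
Conditions: SnCl4 (2 equiv), CH2Cl2, −78 → 0 °C; aq. NaHCO3
Reagents that add atoms: none
Why: β-Keto-ester-terminated cationic cyclisation of a β-cyclogeranyl-type alkene: the acid released on tin enolate formation protonates C5, and the tertiary C10 cation is captured by C9 of the chelated enol through a chair-like six-membered transition state (6-endo with respect to the enol), any O-cyclised enol ether being expected to revert under the Lewis acid. C5 and C10 are set together: the chair with the C6 tether equatorial gives the trans fusion (5α-H anti to 10β-CH3), and the sense relative to C3/C4 follows from the transition state that keeps bromine and the C4 allyl group equatorial; this second preference rests only on the equatorial preference of bromine, so the other trans-fused diastereomer is to be separated here. The terminal alkenes and the neopentylic bromide are too poorly basic or ionisable to take part.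

Step 9
Reactants: 17 methyl 4-hydroxy-3-methylbenzoate; 4 N-bromosuccinimide
Product: 18 methyl 3-bromo-4-hydroxy-5-methylbenzoate
Conditions: NBS (1.0 equiv), MeCN, 0 °C → rt
Reagents that add atoms: N-bromosuccinimide, O=C1CCC(=O)N1Br
Why: Electrophilic aromatic bromination; the para position of the phenol carries the ester and one ortho position the methyl group, so bromine enters the remaining ortho position.

Step 10
Reactants: 18 methyl 3-bromo-4-hydroxy-5-methylbenzoate
Product: 19 methyl 3-bromo-5-methyl-4-(pivaloyloxy)benzoate
Conditions: t-BuCOCl, Et3N, DMAP (cat.), CH2Cl2, 0 °C → rt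
Reagents that add atoms: pivaloyl chloride, CC(C)(C)C(=O)Cl
Why: DMAP-catalysed O-acylation of the hindered phenol; the pivalate should withstand radical bromination, enolates, borane chemistry and ylides at low temperature, and it falls together with the methyl ester in step 18.

Step 11
Reactants: 19 methyl 3-bromo-5-methyl-4-(pivaloyloxy)benzoate; 4 N-bromosuccinimide
Product: 20 methyl 3-bromo-5-(bromomethyl)-4-(pivaloyloxy)benzoate
Conditions: NBS (1.05 equiv), AIBN (5 mol %), PhCF3, 85 °C
Reagents that add atoms: N-bromosuccinimide, O=C1CCC(=O)N1Br
Why: Wohl–Ziegler radical bromination of the benzylic methyl group; the ring is deactivated by ester, bromine and acyloxy groups, so only the side chain reacts, and the stoichiometry limits dibromination.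

Step 12
Reactants: 16 bicyclic allyl β-keto ester; 20 methyl 3-bromo-5-(bromomethyl)-4-(pivaloyloxy)benzoate
Product: 21 prop-2-en-1-yl 9-[3-bromo-5-(methoxycarbonyl)-2-(pivaloyloxy)benzyl]-3β-bromo-4β,10β-dimethyl-8-oxo-4α-(prop-2-en-1-yl)-trans-decalin-9-carboxylate (C9 configuration of no consequence)
Conditions: NaH, THF/DMF 4:1, 0 °C; then 20, 0 °C → rt
Reagents that add atoms: methyl 3-bromo-5-(bromomethyl)-4-(pivaloyloxy)benzoate, COC(=O)c1cc(CBr)c(OC(=O)C(C)(C)C)c(Br)c1
Why: C-alkylation of a β-keto ester sodium enolate with a benzylic bromide (SN2) forming C9–C11; the ester fixes alkylation at C9 and not C7, and the electrophile should approach anti to the axial C10 methyl group. The configuration of the new quaternary C9 is irrelevant because the carboxyl group is removed next.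

Step 13
Reactants: 21 benzylated β-keto ester
Product: 22 methyl 3-bromo-5-{[3β-bromo-4β,10β-dimethyl-8-oxo-4α-(prop-2-en-1-yl)-trans-decalin-9β-yl]methyl}-4-(pivaloyloxy)benzoate (5α-H; 9α-H)
Conditions: Pd(OAc)2 (5 mol %), PPh3 (20 mol %), HCO2H/Et3N, THF, rt; then DBU (0.2 equiv), toluene, rt
Reagents that add atoms: none
Why: Tsuji deallylative decarboxylation: zerovalent palladium ionises the allyl ester, formate reduces the π-allyl group to propene and the β-keto carboxylate loses CO2. C9 is set by protonation of the enol on the α face, anti to the axial C10 methyl group, and by base equilibration, both of which should place the arylmethyl group equatorial (9β). At room temperature with PPh3 the aryl bromide is not expected to undergo oxidative addition.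

Step 14
Reactants: 22 C8 ketone with C4 allyl group
Product: 24 methyl 3-bromo-5-{[3β-bromo-4α-(3-hydroxypropyl)-4β,10β-dimethyl-8-oxo-trans-decalin-9β-yl]methyl}-4-(pivaloyloxy)benzoate, via pinacol boronate 23 (not isolated)
Conditions: pinacolborane, RhCl(PPh3)3 (3 mol %), THF, rt; then NaBO3·4H2O, THF/H2O, rt
Reagents that add atoms: pinacolborane (boron of 23), B1OC(C)(C)C(C)(C)O1; sodium perborate (oxygen), [Na+].[O-]OB=O
Why: Rhodium-catalysed anti-Markovnikov hydroboration of the terminal alkene and oxidation of the C–B bond; under catalysis the alkene should react ahead of the hindered C8 ketone, and perborate is mild enough for the aryl pivalate and the methyl ester.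

Step 15
Reactants: 24 primary alcohol
Product: 25 methyl 3-bromo-5-{[3β-bromo-4β,10β-dimethyl-8-oxo-4α-(3-oxopropyl)-trans-decalin-9β-yl]methyl}-4-(pivaloyloxy)benzoate
Conditions: Dess–Martin periodinane, NaHCO3, CH2Cl2, 0 °C → rt
Reagents that add atoms: none
Why: Dess–Martin oxidation of the primary alcohol to the aldehyde under buffered conditions that should not epimerise C9.

Step 16
Reactants: 25 aldehyde; 26 isopropyltriphenylphosphonium iodide
Product: 27 methyl 3-bromo-5-{[3β-bromo-4β,10β-dimethyl-4α-(4-methylpent-3-en-1-yl)-8-oxo-trans-decalin-9β-yl]methyl}-4-(pivaloyloxy)benzoate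
Conditions: 26, n-BuLi, THF, 0 °C; then 25, −78 → 0 °C
Reagents that add atoms: isopropyltriphenylphosphonium iodide, CC(C)[P+](c1ccccc1)(c1ccccc1)c1ccccc1.[I-]
Why: Wittig olefination with the non-stabilised isopropylidene ylide; at low temperature the aldehyde should react far faster than the hindered C8 ketone or the esters, and the trisubstituted alkene has no geometry to control.

Step 17
Reactants: 27 C8 ketone; 28 dibromomethane
Product: 29 methyl 3-bromo-5-{[3β-bromo-4β,10β-dimethyl-8-methylidene-4α-(4-methylpent-3-en-1-yl)-trans-decalin-9β-yl]methyl}-4-(pivaloyloxy)benzoate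
Conditions: Zn, CH2Br2, TiCl4, THF (−40 → 5 °C, pre-formed reagent); then 27, CH2Cl2, rt
Reagents that add atoms: dibromomethane, BrCBr
Why: Takai–Lombardo methylenation; the reagent is non-basic, so C9 is not epimerised, it converts hindered enolisable ketones, and it should leave the esters, both bromides and the trisubstituted alkene alone, giving C8=C17 with unambiguous regiochemistry.

Step 18
Reactants: 29 methyl ester aryl pivalate
Product: 30 callophycoic acid H
Conditions: LiOH·H2O (6 equiv), THF/MeOH/H2O, 40 °C; then 1 M HCl to pH 4, 0 °C
Reagents that add atoms: lithium hydroxide, [Li+].[OH-]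
Why: Hydroxide cleaves the methyl ester and the aryl pivalate in one operation; the equatorial neopentylic bromide offers neither a backside for substitution nor an antiperiplanar hydrogen for elimination. Acid is limited to a cold, brief neutralisation so that no alkene migrates and the phenol does not add to C8.

## Compound list

1 | 2-methylcyclohex-2-en-1-one | CC1=CCCCC1=O | starting material
2 | diisopropyl allylboronate | C=CCB(OC(C)C)OC(C)C | starting material
3 | (1R)-2-methyl-1-(prop-2-en-1-yl)cyclohex-2-en-1-ol | C=CC[C@]1(O)CCCC=C1C | intermediate
4 | N-bromosuccinimide | O=C1CCC(=O)N1Br | starting material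
5 | (2R,3R)-3-bromo-2-methyl-2-(prop-2-en-1-yl)cyclohexan-1-one | O=C1[C@@](C)(CC=C)[C@H](Br)CCC1 | intermediate
6 | iodomethane | CI | starting material
7 | (2R,3R)-3-bromo-2,6-dimethyl-2-(prop-2-en-1-yl)cyclohexan-1-one, C6 epimers | O=C1[C@@](C)(CC=C)[C@H](Br)CCC1C | intermediate
8 | (5R,6R)-5-bromo-2,6-dimethyl-6-(prop-2-en-1-yl)cyclohex-1-en-1-yl trifluoromethanesulfonate | CC1=C(OS(=O)(=O)C(F)(F)F)[C@@](C)(CC=C)[C@H](Br)CC1 | intermediate
9 | (3-ethoxy-3-oxopropyl)zinc bromide | CCOC(=O)CC[Zn]Br | starting material
10 | ethyl 3-[(5R,6R)-5-bromo-2,6-dimethyl-6-(prop-2-en-1-yl)cyclohex-1-en-1-yl]propanoate | CC1=C(CCC(=O)OCC)[C@@](C)(CC=C)[C@H](Br)CC1 | intermediate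
11 | 3-[(5R,6R)-5-bromo-2,6-dimethyl-6-(prop-2-en-1-yl)cyclohex-1-en-1-yl]propanoic acid | CC1=C(CCC(=O)O)[C@@](C)(CC=C)[C@H](Br)CC1 | intermediate
12 | 2,2-dimethyl-1,3-dioxane-4,6-dione (Meldrum's acid) | CC1(C)OC(=O)CC(=O)O1 | starting material
13 | prop-2-en-1-ol | C=CCO | starting material
14 | 5-{3-[(5R,6R)-5-bromo-2,6-dimethyl-6-(prop-2-en-1-yl)cyclohex-1-en-1-yl]propanoyl}-2,2-dimethyl-1,3-dioxane-4,6-dione | CC1=C(CCC(=O)C2C(=O)OC(C)(C)OC2=O)[C@@](C)(CC=C)[C@H](Br)CC1 | intermediate
15 | prop-2-en-1-yl 5-[(5R,6R)-5-bromo-2,6-dimethyl-6-(prop-2-en-1-yl)cyclohex-1-en-1-yl]-3-oxopentanoate | CC1=C(CCC(=O)CC(=O)OCC=C)[C@@](C)(CC=C)[C@H](Br)CC1 | intermediate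
16 | prop-2-en-1-yl 3β-bromo-4β,10β-dimethyl-8-oxo-4α-(prop-2-en-1-yl)-trans-decalin-9-carboxylate (5α-H; C9 epimers and enol) | O=C1CC[C@@H]2[C@@](C)(CC=C)[C@H](Br)CC[C@@]2(C)C1C(=O)OCC=C | intermediate
17 | methyl 4-hydroxy-3-methylbenzoate | COC(=O)c1ccc(O)c(C)c1 | starting material
18 | methyl 3-bromo-4-hydroxy-5-methylbenzoate | COC(=O)c1cc(C)c(O)c(Br)c1 | intermediate
19 | methyl 3-bromo-5-methyl-4-(pivaloyloxy)benzoate | COC(=O)c1cc(C)c(OC(=O)C(C)(C)C)c(Br)c1 | intermediate
20 | methyl 3-bromo-5-(bromomethyl)-4-(pivaloyloxy)benzoate | COC(=O)c1cc(CBr)c(OC(=O)C(C)(C)C)c(Br)c1 | intermediate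
21 | prop-2-en-1-yl 9-[3-bromo-5-(methoxycarbonyl)-2-(pivaloyloxy)benzyl]-3β-bromo-4β,10β-dimethyl-8-oxo-4α-(prop-2-en-1-yl)-trans-decalin-9-carboxylate (C9 unassigned) | O=C1CC[C@@H]2[C@@](C)(CC=C)[C@H](Br)CC[C@@]2(C)C1(Cc1cc(C(=O)OC)cc(Br)c1OC(=O)C(C)(C)C)C(=O)OCC=C | intermediate
22 | methyl 3-bromo-5-{[3β-bromo-4β,10β-dimethyl-8-oxo-4α-(prop-2-en-1-yl)-trans-decalin-9β-yl]methyl}-4-(pivaloyloxy)benzoate | O=C1CC[C@@H]2[C@@](C)(CC=C)[C@H](Br)CC[C@@]2(C)[C@@H]1Cc1cc(C(=O)OC)cc(Br)c1OC(=O)C(C)(C)C | intermediate
23 | methyl 3-bromo-5-{[3β-bromo-4β,10β-dimethyl-8-oxo-4α-[3-(4,4,5,5-tetramethyl-1,3,2-dioxaborolan-2-yl)propyl]-trans-decalin-9β-yl]methyl}-4-(pivaloyloxy)benzoate | O=C1CC[C@@H]2[C@@](C)(CCCB3OC(C)(C)C(C)(C)O3)[C@H](Br)CC[C@@]2(C)[C@@H]1Cc1cc(C(=O)OC)cc(Br)c1OC(=O)C(C)(C)C | intermediate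
24 | methyl 3-bromo-5-{[3β-bromo-4α-(3-hydroxypropyl)-4β,10β-dimethyl-8-oxo-trans-decalin-9β-yl]methyl}-4-(pivaloyloxy)benzoate | O=C1CC[C@@H]2[C@@](C)(CCCO)[C@H](Br)CC[C@@]2(C)[C@@H]1Cc1cc(C(=O)OC)cc(Br)c1OC(=O)C(C)(C)C | intermediate
25 | methyl 3-bromo-5-{[3β-bromo-4β,10β-dimethyl-8-oxo-4α-(3-oxopropyl)-trans-decalin-9β-yl]methyl}-4-(pivaloyloxy)benzoate | O=C1CC[C@@H]2[C@@](C)(CCC=O)[C@H](Br)CC[C@@]2(C)[C@@H]1Cc1cc(C(=O)OC)cc(Br)c1OC(=O)C(C)(C)C | intermediate
26 | isopropyltriphenylphosphonium iodide | CC(C)[P+](c1ccccc1)(c1ccccc1)c1ccccc1.[I-] | starting material
27 | methyl 3-bromo-5-{[3β-bromo-4β,10β-dimethyl-4α-(4-methylpent-3-en-1-yl)-8-oxo-trans-decalin-9β-yl]methyl}-4-(pivaloyloxy)benzoate | O=C1CC[C@@H]2[C@@](C)(CCC=C(C)C)[C@H](Br)CC[C@@]2(C)[C@@H]1Cc1cc(C(=O)OC)cc(Br)c1OC(=O)C(C)(C)C | intermediate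
28 | dibromomethane | BrCBr | starting material
29 | methyl 3-bromo-5-{[3β-bromo-4β,10β-dimethyl-8-methylidene-4α-(4-methylpent-3-en-1-yl)-trans-decalin-9β-yl]methyl}-4-(pivaloyloxy)benzoate | C=C1CC[C@@H]2[C@@](C)(CCC=C(C)C)[C@H](Br)CC[C@@]2(C)[C@@H]1Cc1cc(C(=O)OC)cc(Br)c1OC(=O)C(C)(C)C | intermediate
30 | callophycoic acid H | C=C1CC[C@@H]2[C@@](C)(CCC=C(C)C)[C@H](Br)CC[C@@]2(C)[C@@H]1Cc1cc(C(=O)O)cc(Br)c1O | target

## Step count and least certain steps

Total step count: 18 (15 on the main line, 3 for arene fragment 20). Longest linear sequence: 15 steps (steps 1–8 and 12–18).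

**Step 2 (key step).** The likeliest failure is that the bromonium ion is intercepted before the allyl group moves: closure of the hydroxyl group onto the bromonium ion of the other face, capture by succinimide or solvent, or ring contraction, because a plain allyl group migrates less readily than aryl or strained-ring bonds. Fallback, still the same disconnection: from 3, silylation (Me3SiCl, imidazole) gives the trimethylsilyl ether F1. With 4 in CH2Cl2/MeNO2 at low temperature the oxygen has no proton to lose, so epoxide closure is shut off, and the silyloxy group is the stronger donor for the 1,2-shift. Loss of the silyl group from the silyloxocarbenium ion returns to the route at 5.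

**Step 8.** The likeliest failure is poor facial selectivity of ring closure relative to C3/C4. Closure on either face of ring A gives a trans-fused decalin, and the two transition states differ mainly in bromine being equatorial or axial. Cis closure and O-cyclisation are lesser risks. Fallback with auxiliary control: from 11 by way of 14, the acylketene is trapped with 8-phenylmenthol (whichever enantiomer reinforces the substrate) instead of 13, giving the 8-phenylmenthyl keto ester F2. The aryl group of the auxiliary shields one face of the tin-chelated enol, and through the chair transition state the enol face fixes the face of C10. SnCl4 closure gives the bicyclic 8-phenylmenthyl keto ester F3. DMAP-catalysed ester exchange with 13 in hot toluene, possible because C9 still bears hydrogen, returns to the route at 16.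

**Step 12.** The likeliest failure is O-alkylation or no reaction, because C9 is flanked by the quaternary C10 and the new bond makes two adjacent quaternary carbons. The fallback reverses the polarity so that the new bond forms at an unhindered methylene carbon. From 16, Pd(PPh3)4 and morpholine remove the allyl group, and the β-keto acid is treated in the same flask with aqueous formaldehyde and diethylamine (decarboxylative Mannich methylenation) to give the 9-methylidene-8-ketone F4. Separately, commercial methyl 3-bromo-4-hydroxybenzoate is iodinated with N-iodosuccinimide to methyl 3-bromo-4-hydroxy-5-iodobenzoate F5, pivaloylated to the iodo pivalate F6, and borylated at the C–I bond (bis(pinacolato)diboron, PdCl2(dppf), KOAc) to the aryl pinacol boronate F7. Rhodium-catalysed conjugate addition of F7 to F4 ([Rh(cod)OH]2, dioxane/H2O) forms C11–C5′, and protonation at C9 from the α face returns to the route at 22. This path also keeps zerovalent palladium away from the bromoarene of the main line.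

**Step 1.** The likeliest failure is insufficient enantioselectivity, because the catalyst must distinguish a ring CH2 from an α-methyl vinyl group, or slow turnover with this hindered enone. Fallback with a different metal and allyl donor: silver-catalysed asymmetric Sakurai–Hosomi allylation of 1 with allyltrimethoxysilane (AgF, (R)-5,5′-bis(diphenylphosphino)-2,2,2′,2′-tetrafluoro-4,4′-bi-1,3-benzodioxole, THF/MeOH, −78 °C), a system that gives 1,2-adducts of cyclic enones, leads directly to 3.

**Step 14.** The likeliest failure is competing reduction of the C8 ketone by the boron hydride, or partial loss of the pivalate during oxidation. Fallback without boron: aldehyde-selective, nitrite-modified Wacker oxidation of the terminal alkene of 22 (PdCl2(PhCN)2, CuCl2, AgNO2, O2, t-BuOH/MeNO2) gives 25 directly. The quaternary C4 next to the allyl group should favour the anti-Markovnikov sense.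

## Further compounds

F1 | step 2 | trimethyl{[(1R)-2-methyl-1-(prop-2-en-1-yl)cyclohex-2-en-1-yl]oxy}silane | C=CC[C@]1(O[Si](C)(C)C)CCCC=C1C
F2 | step 8 | 8-phenylmenthyl 5-[(5R,6R)-5-bromo-2,6-dimethyl-6-(prop-2-en-1-yl)cyclohex-1-en-1-yl]-3-oxopentanoate (configuration of the auxiliary not encoded in the SMILES of F2 and F3) | CC1=C(CCC(=O)CC(=O)OC2CC(C)CCC2C(C)(C)c2ccccc2)[C@@](C)(CC=C)[C@H](Br)CC1
F3 | step 8 | 8-phenylmenthyl 3β-bromo-4β,10β-dimethyl-8-oxo-4α-(prop-2-en-1-yl)-trans-decalin-9-carboxylate | O=C1CC[C@@H]2[C@@](C)(CC=C)[C@H](Br)CC[C@@]2(C)C1C(=O)OC1CC(C)CCC1C(C)(C)c1ccccc1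
F4 | step 12 | 3β-bromo-4β,10β-dimethyl-9-methylidene-4α-(prop-2-en-1-yl)-trans-decalin-8-one | O=C1CC[C@@H]2[C@@](C)(CC=C)[C@H](Br)CC[C@@]2(C)C1=C
F5 | step 12 | methyl 3-bromo-4-hydroxy-5-iodobenzoate | COC(=O)c1cc(Br)c(O)c(I)c1
F6 | step 12 | methyl 3-bromo-5-iodo-4-(pivaloyloxy)benzoate | COC(=O)c1cc(Br)c(OC(=O)C(C)(C)C)c(I)c1
F7 | step 12 | methyl 3-bromo-4-(pivaloyloxy)-5-(4,4,5,5-tetramethyl-1,3,2-dioxaborolan-2-yl)benzoate | COC(=O)c1cc(Br)c(OC(=O)C(C)(C)C)c(B2OC(C)(C)C(C)(C)O2)c1
F0 | step 1 | none | none
F0 | step 14 | none | none
A1 | alternative 1 | trans-fused octalin methyl ester with C3 tert-butyldimethylsilyl ether, C4 3-(tert-butyldiphenylsilyloxy)propyl chain and C8 (4-methoxybenzyloxy)methyl group | COc1ccc(COC[C@@H]2C=C[C@@H]3[C@@](C)(CCCO[Si](c4ccccc4)(c4ccccc4)C(C)(C)C)[C@H](O[Si](C)(C)C(C)(C)C)CC[C@@]3(C)[C@@H]2C(=O)OC)cc1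
A2 | alternative 2 | callophycoic acid H tert-butyl ester | C=C1CC[C@@H]2[C@@](C)(CCC=C(C)C)[C@H](Br)CC[C@@]2(C)[C@@H]1Cc1cc(C(=O)OC(C)(C)C)cc(Br)c1O
A3 | alternative 3 | callophycoic acid H methyl ester | C=C1CC[C@@H]2[C@@](C)(CCC=C(C)C)[C@H](Br)CC[C@@]2(C)[C@@H]1Cc1cc(C(=O)OC)cc(Br)c1O
A4 | alternative 3 | methyl 3-bromo-2-oxo-2H-pyran-5-carboxylate (methyl 3-bromocoumalate) | O=C1OC=C(C(=O)OC)C=C1Br
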